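The rate constants were chosen freely; the flask was simulated.

Late in a run, once target and its isomer share the charge, they stand one to 13, so target holds 7.14 % of it. The question is what stands much earlier.

    starting material + enzyme ⇌ complex (K1 = 2.5 /M, k1 = 4900 /M/s)
    complex → enzyme + target (k2 = 20 /s)
    target + enzyme ⇌ isomer of the product + enzyme, rate k3*[enzyme]*[target] forward; the back reaction follows from the equilibrium constant (K3 = 13, k3 = 28 /M/s)

| setting | red | violet | green |
|---|---|---|---|
| starting material | 0.13 M | 0.13 M (fed, over 80.0 min) | 0.13 M |
| enzyme | 0.01 mol% | 0.01 mol% | 0.01 mol% |
| time | 80 min | 80 min |  |
| remark | everything together in a closed stirred flask, run for 80 min | all but starting material at the start; starting material goes in evenly over 80.0 min, the run ends at 80 min | a single well-mixed tank run continuously and read at steady state, 80 min in it on average |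

- order of the set-ups by the amount of target at the outlet or at the end, in percent of the starting material put in, highest first (red / violet / green)
- amount of target at the outlet or at the end, in percent of the starting material put in, red
- amount of target at the outlet or at the end, in percent of the starting material put in, violet
- amount of target at the outlet or at the end, in percent of the starting material put in, green

- the stated concentrations are those of everything mixed, before any reaction; amounts are the same in each set-up
- the feed brings no volume worth counting
- run time (red): 80 min

I follow one molecule of starting material. It binds free enzyme, and the complex then meets a fork: back at 1960 /s, or on to target at 20 /s. So the effective constant for making target is k1 times the chance of going on. Free enzyme also takes target, with k3.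

Which numbers must I know well? Doubling k1 with K1 held multiplies the effective constant by 1.01, because going back is faster than going on, so k1 need not be known well. Doubling K1 or k2 multiplies it by 1.98, so these two must be. So must k3, the constant of target's loss. The enzyme loading multiplies both rates, so it moves the clock and leaves the fork alone. K3 enters through the way back.

Now the number. The chance of going on is 0.0101, so the effective constant is 49.5 /M/s. I carry s, the selectivity factor, the effective constant divided by k3: 1.77. The rule, for red and violet, where nothing leaves the flask, is that target rises while s times c(starting material) exceeds c(target) minus c(isomer)/K3.

For red I count binding once and leave out the way back. With 3.09 as the enzyme clock, I get 6.19 % starting material left and 33.5 % target.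

The forecast gives 35.6 % for red, 38.6 % for violet and 30.4 % for green, in the order violet > red > green, reasoning that “feeding gradually keeps the newly made target young”. My red figure is lower than its figure.

The simulation gives 35.6 % for red, 38.9 % for violet and 30.4 % for green, in the order violet > red > green. Neither red nor violet is at rest at 80 min. Red holds 6.16 % starting material and 58.3 % isomer, so the rule sets 10.9 % against 31.1 %, and by the rule its target is falling. Violet holds 33.4 % starting material and 27.7 % isomer, so the rule sets 59.0 % against 36.7 %, and by the rule its target is still rising. Violet's 38.9 % is a passing value: at 800 min its target stands at 7.14 %.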